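**Plan**

1. Numbering as in 1H-isochromene: C1H2–O2–C3(dienyl)=C4–C4a=C5(Cl)–C6(=O)–C7(Me)(OH)–C8(OH)–C8a(Ac). The retrosynthesis cuts C4–C4a and O2–C3 together (dienyne side chain + monocyclic ring B triflate), then the 7,8-diol, C6=O, C4a–OTf/C5–Cl, the acetyl methyl and C8a–C1, back to 2-methoxy-5-methylbenzoic acid.
2. Enabling feature: O2–C3=C4–C4a=C5–C6=O is a doubly vinylogous ester. C4a is the β-carbon of the 2-chloro-enone of ring B and can carry a triflate; C3 is the δ-carbon that the C1 hydroxyl on quaternary C8a reaches by 6-endo addition.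
3. Forward: ring B first, by Birch reduction–alkylation of the arene (dearomatization, quaternary C8a), then C5–Cl, C4a–OTf, C6=O and the 7,8-diol. The side chain is made separately. Ring A closes last, in the one-pot step that also joins the two fragments.
4. Stereochemistry: C8a from classical resolution of the Birch acid; C7 and C8 from OsO4 addition to the flat dienone anti to CH2OTIPS (syn to acetyl); the side-chain S center from (2S)-2-methylbutan-1-ol; both new E alkenes from stabilized-ylide Wittig and Horner–Wadsworth–Emmons olefinations.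

Key step: step 11

Remark: which antipode of 1-phenylethylamine gives the less soluble salt with the (R)-acid cannot be predicted; the choice is fixed in a first screen, the acid configuration being secured by X-ray analysis of the salt.

**Route**

Step 1
Reactants: 1 2-methoxy-5-methylbenzoic acid
Product: 2 rac-2-methoxy-5-methyl-1-({[tri(propan-2-yl)silyl]oxy}methyl)cyclohexa-2,5-diene-1-carboxylic acid
Conditions: Li, NH3(l)–THF, t-BuOH (1 equiv), −78 °C; NH3 evaporated; (i-Pr)3SiOCH2Cl, THF, −78 to 0 °C; cold aq. citric acid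
Reagents that add atoms: (chloromethoxy)tri(propan-2-yl)silane, ClCO[Si](C(C)C)(C(C)C)C(C)C
Why: Birch reduction–alkylation: the carboxylate directs 1,4-reduction to C8a and C6, so the methoxy and methyl groups stay on the two remaining double bonds, and the dianion is alkylated at the carboxyl-bearing carbon by the reactive α-chloro ether (as with benzyloxymethyl chloride), which dearomatizes the ring and creates the quaternary carbon as a racemate.

Step 2
Reactants: 2 rac-2-methoxy-5-methyl-1-({[tri(propan-2-yl)silyl]oxy}methyl)cyclohexa-2,5-diene-1-carboxylic acid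
Product: 3 1-phenylethan-1-aminium (1R)-2-methoxy-5-methyl-1-({[tri(propan-2-yl)silyl]oxy}methyl)cyclohexa-2,5-diene-1-carboxylate
Conditions: 1-phenylethylamine (0.55 equiv, enantiomer that crystallizes with the (R)-acid), EtOAc–heptane, 60 to 5 °C; one recrystallization
Reagents that add atoms: 1-phenylethan-1-amine, CC(N)c1ccccc1
Why: Classical resolution by diastereomeric salt crystallization: the quaternary carbon cannot epimerize, so the crystalline salt should carry one enantiomer of the acid, and this is the step that fixes the absolute configuration at C8a.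

Step 3
Reactants: 3 1-phenylethan-1-aminium (1R)-2-methoxy-5-methyl-1-({[tri(propan-2-yl)silyl]oxy}methyl)cyclohexa-2,5-diene-1-carboxylate
Product: 5 1-[(1R)-2-methoxy-5-methyl-1-({[tri(propan-2-yl)silyl]oxy}methyl)cyclohexa-2,5-dien-1-yl]ethan-1-one, via free acid 4 (not isolated)
Conditions: cold 10% aq. citric acid/Et2O; then MeLi (2.5 equiv), Et2O, 0 °C to rt; inverse quench into cold aq. NH4Cl
Reagents that add atoms: methyllithium, [Li]C
Why: After mild release of the acid (the enol ether is spared), MeLi adds to the carboxylate RCO2Li to give RC(OLi)2CH3, which collapses to the methyl ketone only on work-up (ketone synthesis from a carboxylic acid and an organolithium), leaving the quaternary stereocenter untouched.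

Step 4
Reactants: 5 1-[(1R)-2-methoxy-5-methyl-1-({[tri(propan-2-yl)silyl]oxy}methyl)cyclohexa-2,5-dien-1-yl]ethan-1-one
Product: 6 (2S)-2-acetyl-6-chloro-4-methyl-2-({[tri(propan-2-yl)silyl]oxy}methyl)cyclohex-3-en-1-one (both C6 epimers)
Conditions: N-chlorosuccinimide, NaHCO3, THF–H2O, 0 °C
Reagents that add atoms: N-chlorosuccinimide, ClN1C(=O)CCC1=O; water, O
Why: Electrophilic chlorination of the electron-rich methyl enol ether at C5 and hydrolysis of the oxocarbenium ion give the α-chloro ketone regiospecifically (the C7=C8 alkene is far less nucleophilic), and the new C5 stereocenter is of no consequence because it becomes sp2 in the next step.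

Step 5
Reactants: 6 (2S)-2-acetyl-6-chloro-4-methyl-2-({[tri(propan-2-yl)silyl]oxy}methyl)cyclohex-3-en-1-one
Product: 7 (6R)-6-acetyl-2-chloro-4-methyl-6-({[tri(propan-2-yl)silyl]oxy}methyl)cyclohexa-1,4-dien-1-yl trifluoromethanesulfonate
Conditions: KN(SiMe3)2 (0.98 equiv), THF, −78 to −40 °C; PhNTf2, −78 °C to rt
Reagents that add atoms: N-phenylbis(trifluoromethanesulfonimide), O=S(=O)(N(c1ccccc1)S(=O)(=O)C(F)(F)F)C(F)(F)F
Why: Enolate O-sulfonylation: C8a is quaternary and the C5–H between carbonyl and chlorine is far more acidic than the acetyl methyl, so equilibrating deprotonation should give one enolate and one enol triflate, which fixes the coupling site at C4a before C6 is oxidized and so avoids an ambident 1,3-dione.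

Step 6
Reactants: 7 (6R)-6-acetyl-2-chloro-4-methyl-6-({[tri(propan-2-yl)silyl]oxy}methyl)cyclohexa-1,4-dien-1-yl trifluoromethanesulfonate
Product: 8 (6R)-6-acetyl-2-chloro-4-methyl-3-oxo-6-({[tri(propan-2-yl)silyl]oxy}methyl)cyclohexa-1,4-dien-1-yl trifluoromethanesulfonate
Conditions: CrO3, 3,5-dimethylpyrazole, CH2Cl2, −20 °C
Reagents that add atoms: chromium trioxide, O=[Cr](=O)=O
Why: Allylic C–H oxidation: C6 is the only doubly allylic methylene, and its oxidation gives the cross-conjugated 4,4-disubstituted cyclohexa-2,5-dienone, as is usual for Birch-derived 1,4-dienes.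

Step 7
Reactants: 8 (6R)-6-acetyl-2-chloro-4-methyl-3-oxo-6-({[tri(propan-2-yl)silyl]oxy}methyl)cyclohexa-1,4-dien-1-yl trifluoromethanesulfonate
Product: 9 (4R,5R,6S)-6-acetyl-2-chloro-4,5-dihydroxy-4-methyl-3-oxo-6-({[tri(propan-2-yl)silyl]oxy}methyl)cyclohex-1-en-1-yl trifluoromethanesulfonate
Conditions: OsO4 (5 mol%), N-methylmorpholine N-oxide, citric acid, acetone–H2O, rt
Reagents that add atoms: N-methylmorpholine N-oxide, C[N+]1([O-])CCOCC1; water, O
Why: Osmium-catalysed syn-dihydroxylation with N-oxide reoxidation (citric acid keeps the medium acidic): only the trisubstituted C7=C8 alkene can react, since the other is tetrasubstituted and carries Cl and OTf, and on the flat dienone OsO4 should add anti to the bulky CH2OTIPS arm, that is syn to the smaller acetyl group, which sets C7 and C8 (both R) relative to C8a.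

Step 8
Reactants: 10 (2S)-2-methylbutan-1-ol
Product: 12 (2E,4S)-2,4-dimethylhex-2-enal, via (2S)-2-methylbutanal 11 (not isolated)
Conditions: TEMPO (10 mol%), PhI(OAc)2, CH2Cl2, rt; then Ph3P=C(CH3)CHO, 40 °C
Reagents that add atoms: 2-(triphenyl-λ5-phosphanylidene)propanal, CC(C=O)=P(c1ccccc1)(c1ccccc1)c1ccccc1
Why: Non-basic TEMPO/PhI(OAc)2 oxidation gives the configurationally labile α-branched aldehyde, and its in situ Wittig reaction with the stabilized formyl ylide should give the (E)-enal without touching the S center, which comes from the chiral pool.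

Step 9
Reactants: 12 (2E,4S)-2,4-dimethylhex-2-enal
Product: 13 trimethyl[(3E,5E,7S)-5,7-dimethylnona-3,5-dien-1-yn-1-yl]silane
Conditions: (EtO)2P(O)CH2C≡CSiMe3, LiN(SiMe3)2, THF, −78 to 0 °C
Reagents that add atoms: diethyl [3-(trimethylsilyl)prop-2-yn-1-yl]phosphonate, CCOP(=O)(CC#C[Si](C)(C)C)OCC
Why: Horner–Wadsworth–Emmons olefination with the lithiated propargyl phosphonate should give mainly the (E)-alkene and extends the chain to the silyl-protected dienyne.

Step 10
Reactants: 13 trimethyl[(3E,5E,7S)-5,7-dimethylnona-3,5-dien-1-yn-1-yl]silane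
Product: 14 (3E,5E,7S)-5,7-dimethylnona-3,5-dien-1-yne
Conditions: K2CO3 (cat.), MeOH, rt
Reagents that add atoms: none
Why: Methoxide-mediated protodesilylation of the alkynylsilane frees the terminal alkyne for the coupling.

Step 11
Reactants: 9 (4R,5R,6S)-6-acetyl-2-chloro-4,5-dihydroxy-4-methyl-3-oxo-6-({[tri(propan-2-yl)silyl]oxy}methyl)cyclohex-1-en-1-yl trifluoromethanesulfonate; 14 (3E,5E,7S)-5,7-dimethylnona-3,5-dien-1-yne
Product: 17 (7R,8R,8aS)-8a-acetyl-5-chloro-3-[(1E,3E,5S)-3,5-dimethylhepta-1,3-dien-1-yl]-7,8-dihydroxy-7-methyl-1,7,8,8a-tetrahydro-6H-isochromen-6-one, via silyl ether enynone 15 (not isolated), via hydroxy enynone 16 (not isolated)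
Conditions: PdCl2(PPh3)2 (5 mol%), CuI (10 mol%), i-Pr2NEt, THF, rt; then Bu4NF/AcOH (1:1), 0 °C to rt
Reagents that add atoms: none
Why: Zerovalent palladium (formed in situ from PdCl2(PPh3)2) inserts into the C4a–OTf bond of the β-triflyloxy enone, a vinylogous acyl triflate far more reactive than the C5–Cl bond, the acetylide generated from 14 with CuI and the amine transmetalates, and reductive elimination forms the C4–C4a bond; fluoride then frees the C1 hydroxyl, which adds to C3, the δ-carbon of the new enynone, and protonation at C4 gives the dienol ether (O2–C3 bond). The closest known reaction type is the Sonogashira coupling–hydroalkoxylation (cycloisomerization) domino used for isochromenes and pyranones. Ring A closes in the 6-endo-dig mode, which is the vinylogous Michael position and should therefore be preferred over 5-exo-dig attack at C4. No stereocenter is formed, and none of C7, C8 and C8a can epimerize because none is enolizable. The selectivity needed is for the C1 hydroxyl over the C8 and C7 hydroxyls, and ring strain secures it: closure through O8 would put the C4a=C5 double bond at a bridgehead of a bicyclo[3.3.1] system, and O7 cannot reach C3. Acetic acid buffering and a tertiary amine keep the medium too weakly basic for retro-aldol loss of formaldehyde from the β-hydroxy ketone.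

**Compound list**

1 | 2-methoxy-5-methylbenzoic acid | COc1ccc(C)cc1C(=O)O | starting material
2 | rac-2-methoxy-5-methyl-1-({[tri(propan-2-yl)silyl]oxy}methyl)cyclohexa-2,5-diene-1-carboxylic acid | CC1=CC(C(=O)O)(CO[Si](C(C)C)(C(C)C)C(C)C)C(OC)=CC1 | intermediate
3 | 1-phenylethan-1-aminium (1R)-2-methoxy-5-methyl-1-({[tri(propan-2-yl)silyl]oxy}methyl)cyclohexa-2,5-diene-1-carboxylate (single amine enantiomer, drawn without its configuration here and in step 2) | CC1=C[C@@](C(=O)[O-])(CO[Si](C(C)C)(C(C)C)C(C)C)C(OC)=CC1.CC([NH3+])c1ccccc1 | intermediate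
4 | (1R)-2-methoxy-5-methyl-1-({[tri(propan-2-yl)silyl]oxy}methyl)cyclohexa-2,5-diene-1-carboxylic acid | CC1=C[C@@](C(=O)O)(CO[Si](C(C)C)(C(C)C)C(C)C)C(OC)=CC1 | intermediate
5 | 1-[(1R)-2-methoxy-5-methyl-1-({[tri(propan-2-yl)silyl]oxy}methyl)cyclohexa-2,5-dien-1-yl]ethan-1-one | CC1=C[C@@](C(C)=O)(CO[Si](C(C)C)(C(C)C)C(C)C)C(OC)=CC1 | intermediate
6 | (2S)-2-acetyl-6-chloro-4-methyl-2-({[tri(propan-2-yl)silyl]oxy}methyl)cyclohex-3-en-1-one (both C6 epimers) | CC1=C[C@@](C(C)=O)(CO[Si](C(C)C)(C(C)C)C(C)C)C(=O)C(Cl)C1 | intermediate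
7 | (6R)-6-acetyl-2-chloro-4-methyl-6-({[tri(propan-2-yl)silyl]oxy}methyl)cyclohexa-1,4-dien-1-yl trifluoromethanesulfonate | CC1=C[C@@](C(C)=O)(CO[Si](C(C)C)(C(C)C)C(C)C)C(OS(=O)(=O)C(F)(F)F)=C(Cl)C1 | intermediate
8 | (6R)-6-acetyl-2-chloro-4-methyl-3-oxo-6-({[tri(propan-2-yl)silyl]oxy}methyl)cyclohexa-1,4-dien-1-yl trifluoromethanesulfonate | CC1=C[C@@](C(C)=O)(CO[Si](C(C)C)(C(C)C)C(C)C)C(OS(=O)(=O)C(F)(F)F)=C(Cl)C1=O | intermediate
9 | (4R,5R,6S)-6-acetyl-2-chloro-4,5-dihydroxy-4-methyl-3-oxo-6-({[tri(propan-2-yl)silyl]oxy}methyl)cyclohex-1-en-1-yl trifluoromethanesulfonate | FC(F)(F)S(=O)(=O)OC1=C(Cl)C(=O)[C@](C)(O)[C@H](O)[C@@]1(C(C)=O)CO[Si](C(C)C)(C(C)C)C(C)C | intermediate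
10 | (2S)-2-methylbutan-1-ol | CC[C@H](C)CO | starting material
11 | (2S)-2-methylbutanal | CC[C@H](C)C=O | intermediate
12 | (2E,4S)-2,4-dimethylhex-2-enal | CC[C@H](C)/C=C(C)/C=O | intermediate
13 | trimethyl[(3E,5E,7S)-5,7-dimethylnona-3,5-dien-1-yn-1-yl]silane | CC[C@H](C)/C=C(C)/C=C/C#C[Si](C)(C)C | intermediate
14 | (3E,5E,7S)-5,7-dimethylnona-3,5-dien-1-yne | CC[C@H](C)/C=C(C)/C=C/C#C | intermediate
15 | (4S,5R,6R)-4-acetyl-2-chloro-3-[(3E,5E,7S)-5,7-dimethylnona-3,5-dien-1-yn-1-yl]-5,6-dihydroxy-6-methyl-4-({[tri(propan-2-yl)silyl]oxy}methyl)cyclohex-2-en-1-one | CC[C@H](C)/C=C(C)/C=C/C#CC1=C(Cl)C(=O)[C@](C)(O)[C@H](O)[C@@]1(C(C)=O)CO[Si](C(C)C)(C(C)C)C(C)C | intermediate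
16 | (4S,5R,6R)-4-acetyl-2-chloro-3-[(3E,5E,7S)-5,7-dimethylnona-3,5-dien-1-yn-1-yl]-5,6-dihydroxy-4-(hydroxymethyl)-6-methylcyclohex-2-en-1-one | CC[C@H](C)/C=C(C)/C=C/C#CC1=C(Cl)C(=O)[C@](C)(O)[C@H](O)[C@@]1(C(C)=O)CO | intermediate
17 | (7R,8R,8aS)-8a-acetyl-5-chloro-3-[(1E,3E,5S)-3,5-dimethylhepta-1,3-dien-1-yl]-7,8-dihydroxy-7-methyl-1,7,8,8a-tetrahydro-6H-isochromen-6-one | CC[C@H](C)/C=C(C)/C=C/C1=CC2=C(Cl)C(=O)[C@](C)(O)[C@H](O)[C@@]2(C(C)=O)CO1 | target

**Count and risks**

Total steps: 11. Longest linear sequence: 8 steps (steps 1 to 7, then step 11).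

Steps most likely to fail:

Step 7 (dihydroxylation). What may go wrong: slow osmylation of the hindered, electron-poor enone alkene; poor facial discrimination between the acetyl and CH2OTIPS faces; hydrolysis of the vinylogous triflate; or deacylative aromatization of the 4-acyl dienone. The fallback sets out from 7 and comes back at 9. The acetyl group of 7 is reduced with NaBH4 (MeOH, 0 °C) to the carbinol F1. Its hydroxyl then acts as a hydrogen-bond donor that steers stoichiometric OsO4·TMEDA (CH2Cl2, −78 °C) onto the isolated C7=C8 alkene from the face of the hydroxyethyl arm, giving the triol F2. The cis-7,8-diol is capped as the acetonide F3 (2,2-dimethoxypropane, PPTS). Oxidation with CrO3–3,5-dimethylpyrazole returns the carbinol to the acetyl group and oxidizes the allylic C6 methylene, giving the acetonide of 9, F4. Aqueous acetic acid then removes the acetonide to give 9.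

Step 11 (coupling–cyclization). What may go wrong: retro-aldol loss of formaldehyde once the C1 alkoxide of 16 is formed, homocoupling of the alkyne, or incomplete ring closure. The fallback sets out from 9 and 14 and comes back at 17. The sequence is run stepwise and without an anionic conjugate addition: the coupling product 15 is isolated, the silyl group is removed under acidic conditions (HF·pyridine, THF) to give 16, and ring A is closed by π-acid catalysis (AuCl3 or AgOTf, CH2Cl2, rt), a metal-catalysed 6-endo-dig hydroalkoxylation of the alkyne. No compound beyond 15 and 16 is made (F0).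

Step 6 (allylic oxidation). What may go wrong: low conversion because the chloro- and triflyloxy-substituted alkene deactivates the C6–H bonds, or competing oxidation of the allylic methyl group. The fallback sets out from 7 and comes back at 8. It is a two-step oxidation by a different mechanism: SeO2 (cat.)/t-BuOOH allylic hydroxylation (ene reaction, then [2,3]-shift, which targets the CH2 on the more substituted alkene carbon C7) gives the allylic alcohol F5, and MnO2 oxidizes this doubly allylic alcohol to 8.

**Further compounds**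

F1 | step 7 | 1-hydroxyethyl analogue of 7 (acetyl reduced, both carbinol epimers) | CC1=C[C@@](C(C)O)(CO[Si](C(C)C)(C(C)C)C(C)C)C(OS(=O)(=O)C(F)(F)F)=C(Cl)C1
F2 | step 7 | cis-7,8-diol of F1, hydroxyls on the face of the hydroxyethyl arm | FC(F)(F)S(=O)(=O)OC1=C(Cl)C[C@](C)(O)[C@H](O)[C@@]1(C(C)O)CO[Si](C(C)C)(C(C)C)C(C)C
F3 | step 7 | 7,8-O-isopropylidene acetal of F2 | FC(F)(F)S(=O)(=O)OC1=C(Cl)C[C@]2(C)OC(C)(C)O[C@@H]2[C@@]1(C(C)O)CO[Si](C(C)C)(C(C)C)C(C)C
F4 | step 7 | 7,8-O-isopropylidene acetal of 9 | FC(F)(F)S(=O)(=O)OC1=C(Cl)C(=O)[C@]2(C)OC(C)(C)O[C@@H]2[C@@]1(C(C)=O)CO[Si](C(C)C)(C(C)C)C(C)C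
F0 | step 11 | none | none
F5 | step 6 | C6 allylic alcohol of 7 (hydroxyl on the doubly allylic carbon, both epimers) | CC1=C[C@@](C(C)=O)(CO[Si](C(C)C)(C(C)C)C(C)C)C(OS(=O)(=O)C(F)(F)F)=C(Cl)C1O
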